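**Plan**
1. Retrosynthetic cuts, in order: the two O–Si bonds (phenol masks); the C2–C1' bond between ring C and ring B; then, on ring B alone, the C1'–B bond and the two aryl–CH2 (prenyl) bonds.
2. Enabling feature: C2 is the β-carbon of the C4 ketone. With ring C raised to the chromone level (C2=C3–C4=O next to O1), rings A and C form a flat, prochiral Michael acceptor that accepts an aryl–metal at C2.
3. Ring B is a symmetric 2,6-diprenylphenol. Its C1' (para to O) is the only ring C–H without an ortho neighbour, so a sterically governed C–H borylation places boron on the atom that must bond to C2.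
4. Forward order: 2,6-dibromophenol → silyl ether → double prenyl cross-coupling → C–H borylation → boronic acid; 7-hydroxychromone → silyl ether; union of the two halves; global desilylation. No ring is built, since rings A and C are bought fused and ring B is bought aromatic.
5. Stereochemistry: the single centre C2 (S) is set during the fragment union by an (S)-configured biaryl diphosphine on rhodium. A buffered, non-basic last step preserves it.

Key step: step 6

Remark: CIP analysis of the given SMILES gives (S) at C2 (O1 > aryl > C3 > H). The three starting materials are assumed to be catalogue chemicals.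

Step 1
Reactants: 1 2,6-dibromophenol
Product: 2 tert-butyl(2,6-dibromophenoxy)dimethylsilane
Conditions: TBSCl, imidazole, DMF, 23 °C
Reagents that add atoms: tert-butyldimethylsilyl chloride, CC(C)(C)[Si](C)(C)Cl
Why: Imidazole-promoted O-silylation of an acidic phenol, giving a mask that can later be removed by fluoride without acid, base or hydrogen and so spares the prenyl groups and C2.

Step 2
Reactants: 2 tert-butyl(2,6-dibromophenoxy)dimethylsilane; 3 tributyl(3-methylbut-2-enyl)stannane (2.5 equiv)
Product: 4 tert-butyl[2,6-bis(3-methylbut-2-enyl)phenoxy]dimethylsilane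
Conditions: Pd(PPh3)4 (10 mol %), toluene, 110 °C
Reagents that add atoms: none
Why: Double Stille coupling under base-free and fluoride-free conditions, which keep the silyl ether, with reductive elimination at the unsubstituted terminus of the prenyl–palladium intermediate expected to give the linear prenyl arene at both C–Br sites.

Step 3
Reactants: 4 tert-butyl[2,6-bis(3-methylbut-2-enyl)phenoxy]dimethylsilane
Product: 5 2-[4-(tert-butyldimethylsilyloxy)-3,5-bis(3-methylbut-2-enyl)phenyl]-4,4,5,5-tetramethyl-1,3,2-dioxaborolane
Conditions: [Ir(OMe)(cod)]2 (1.5 mol %), 4,4'-di-tert-butyl-2,2'-bipyridine (3 mol %), B2pin2 (1.0 equiv), THF, 70 °C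
Reagents that add atoms: bis(pinacolato)diboron, CC1(C)OB(OC1(C)C)B1OC(C)(C)C(C)(C)O1
Why: Iridium-catalysed arene C–H borylation is governed by sterics, so only the C–H para to oxygen (no ortho substituent) should react, and the trisubstituted prenyl alkenes are poor partners for hydroboration.

Step 4
Reactants: 5 the pinacol boronate
Product: 6 [4-(tert-butyldimethylsilyloxy)-3,5-bis(3-methylbut-2-enyl)phenyl]boronic acid
Conditions: NaIO4 (3 equiv), NH4OAc (3 equiv), acetone/H2O 2:1, 23 °C
Reagents that add atoms: water, O
Why: Oxidative hydrolysis of a pinacol boronate, in which periodate cleaves the released pinacol and draws the equilibrium to the free boronic acid near neutral pH, where isolated alkenes and the hindered aryl silyl ether are inert.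

Step 5
Reactants: 7 7-hydroxy-4H-chromen-4-one (7-hydroxychromone)
Product: 8 7-(triisopropylsilyloxy)-4H-chromen-4-one
Conditions: TIPSCl, imidazole, DMF, 23 °C
Reagents that add atoms: triisopropylsilyl chloride, CC(C)[Si](Cl)(C(C)C)C(C)C
Why: Imidazole-promoted O-silylation, using the bulkier TIPS group because this electron-poor aryl silyl ether must survive the aqueous base of step 6 and must prevent formation of a phenoxide that would deactivate the enone.

Step 6
Reactants: 8 7-(triisopropylsilyloxy)-4H-chromen-4-one; 6 the arylboronic acid (1.5 equiv)
Product: 9 (2S)-2-[4-(tert-butyldimethylsilyloxy)-3,5-bis(3-methylbut-2-enyl)phenyl]-7-(triisopropylsilyloxy)chroman-4-one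
Conditions: [RhCl(C2H4)2]2 (2.5 mol %), (S)-MeO-F12-BIPHEP [(S)-(6,6'-dimethoxybiphenyl-2,2'-diyl)bis[bis(3,4,5-trifluorophenyl)phosphine]] (5.5 mol %), KOH (0.3 equiv), toluene/H2O 10:1, 25 °C
Reagents that add atoms: none
Why: Hayashi–Miyaura asymmetric 1,4-addition: the hydroxo complex of monovalent rhodium transmetalates with 6 to an aryl–rhodium species, the C2=C3 bond of 8 binds and inserts so that the aryl group goes to C2 and rhodium to C3 (oxa-π-allyl enolate), and water protonates the enolate, releasing 9 and restoring Rh–OH. The closest known reaction type is this same addition of arylboronic acids to 4-chromones to give flavanones, so only the substrates are new. No ring is closed, because ring C is already present as the flat, prochiral chromone. C2 is controlled by the ligand alone: in the quadrant model for (S)-configured biaryl diphosphines a cyclic enone binds through the face that leads to (S)-3-arylcycloalkanones, and this maps onto (2S) here because replacing the ring CH2 by O1 leaves the sense of the CIP sequence unchanged; the (R)-ligand is available should the sense prove opposite. The step needs 1,4- over 1,2-addition, enolate protonation faster than β-aryloxide elimination (ring opening to the 2'-hydroxychalcone, which would erase C2) and no second addition to the product ketone, and the electron-poor ligand, room temperature, the mostly non-polar two-phase medium and substoichiometric base should secure all three. The boron-bearing carbon has no ortho substituent, the trisubstituted prenyl alkenes are too hindered to bind or insert, and both phenols are masked so that no phenoxide can deactivate the enone or open ring C.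

Step 7
Reactants: 9 the bis-silyl flavanone
Product: 10 (2S)-7-hydroxy-2-[4-hydroxy-3,5-bis(3-methylbut-2-enyl)phenyl]chroman-4-one (target)
Conditions: TBAF (2.4 equiv), AcOH (2.6 equiv), THF, 0 °C; aq. NH4Cl work-up
Reagents that add atoms: none
Why: Fluoride-induced cleavage of both aryl silyl ethers, with the acetic acid buffer protonating each phenoxide as it forms so that neither retro-oxa-Michael opening of ring C (racemisation at C2) nor acid-induced cyclisation of the ortho-prenylphenol to a chroman should occur.

**Compound list**
1 | 2,6-dibromophenol | Oc1c(Br)cccc1Br | starting material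
2 | tert-butyl(2,6-dibromophenoxy)dimethylsilane | CC(C)(C)[Si](C)(C)Oc1c(Br)cccc1Br | intermediate
3 | tributyl(3-methylbut-2-enyl)stannane | CCCC[Sn](CCCC)(CCCC)CC=C(C)C | starting material
4 | tert-butyl[2,6-bis(3-methylbut-2-enyl)phenoxy]dimethylsilane | CC(C)=CCc1cccc(CC=C(C)C)c1O[Si](C)(C)C(C)(C)C | intermediate
5 | 2-[4-(tert-butyldimethylsilyloxy)-3,5-bis(3-methylbut-2-enyl)phenyl]-4,4,5,5-tetramethyl-1,3,2-dioxaborolane | CC(C)=CCc1cc(B2OC(C)(C)C(C)(C)O2)cc(CC=C(C)C)c1O[Si](C)(C)C(C)(C)C | intermediate
6 | [4-(tert-butyldimethylsilyloxy)-3,5-bis(3-methylbut-2-enyl)phenyl]boronic acid | CC(C)=CCc1cc(B(O)O)cc(CC=C(C)C)c1O[Si](C)(C)C(C)(C)C | intermediate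
7 | 7-hydroxy-4H-chromen-4-one | O=c1ccoc2cc(O)ccc12 | starting material
8 | 7-(triisopropylsilyloxy)-4H-chromen-4-one | CC(C)[Si](Oc1ccc2c(=O)ccoc2c1)(C(C)C)C(C)C | intermediate
9 | (2S)-2-[4-(tert-butyldimethylsilyloxy)-3,5-bis(3-methylbut-2-enyl)phenyl]-7-(triisopropylsilyloxy)chroman-4-one | CC(C)=CCc1cc([C@@H]2CC(=O)c3ccc(O[Si](C(C)C)(C(C)C)C(C)C)cc3O2)cc(CC=C(C)C)c1O[Si](C)(C)C(C)(C)C | intermediate
10 | (2S)-7-hydroxy-2-[4-hydroxy-3,5-bis(3-methylbut-2-enyl)phenyl]chroman-4-one | CC(C)=CCc1cc([C@@H]2CC(=O)c3ccc(O)cc3O2)cc(CC=C(C)C)c1O | target

Total step count: 7. Longest linear sequence: 6 (steps 1, 2, 3, 4, 6, 7).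

**Steps most likely to fail**

Step 6. Possible failures:
- Insertion into the electron-rich vinylogous ester may be slow.
- Protodeboronation of the electron-rich boronic acid may outrun the addition.
- Facial purity may erode through reversible opening of ring C.

Fallback (stereocentre from resolution instead of from the C–C bond formation):
- It sets out from 6 and 8. These are joined with the much more active achiral catalyst [Rh(OH)(cod)]2 in dioxane/H2O, giving the racemic bis-silyl flavanone F1.
- F1 is then submitted to a Noyori-type asymmetric transfer hydrogenation run as a kinetic resolution, with RuCl(p-cymene)[(R,R)-TsDPEN] and HCO2H/Et3N.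
- This catalyst should deliver hydride to give (4R)-alcohols. It should therefore consume the (2R)-ketone as the matched substrate, forming the (2R,4R)-cis-flavan-4-ol F2.
- The unreacted (2S)-ketone is separated by chromatography, and the route is rejoined at 9.

Step 3. Possible failure: hydroboration or isomerisation of the prenyl double bonds by iridium boryl/hydride species may compete with arene C–H activation.

Fallback (borylation before any alkene is present):
- It sets out from 2, which is borylated under the same type of iridium catalysis at the C–H meta to both bromines. This gives 2-[3,5-dibromo-4-(tert-butyldimethylsilyloxy)phenyl]-4,4,5,5-tetramethyl-1,3,2-dioxaborolane F3.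
- A base-free double Stille coupling of F3 with 3 follows. The pinacol boronate is a spectator because no base activates it, and the route is rejoined at 5.

Step 2. Possible failures:
- The reaction may stall after the first coupling.
- Isoprene may be lost by β-hydride elimination from the prenyl–palladium species.
- Coupling may occur through the tertiary terminus (reverse prenylation).

Fallback (build the prenyl groups in two stages):
- It sets out from 2, which is coupled twice with allyltributylstannane. This partner has no regiochemical ambiguity. The product is tert-butyl(2,6-diallylphenoxy)dimethylsilane F4.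
- Double cross-metathesis of F4 with excess 2-methyl-2-butene and second-generation Grubbs catalyst in CH2Cl2 at 40 °C converts both allyl groups into prenyl groups, and the route is rejoined at 4.

**Further compounds**
F1 | step 6 | racemic 2-[4-(tert-butyldimethylsilyloxy)-3,5-bis(3-methylbut-2-enyl)phenyl]-7-(triisopropylsilyloxy)chroman-4-one | CC(C)=CCc1cc(C2CC(=O)c3ccc(O[Si](C(C)C)(C(C)C)C(C)C)cc3O2)cc(CC=C(C)C)c1O[Si](C)(C)C(C)(C)C
F2 | step 6 | (2R,4R)-2-[4-(tert-butyldimethylsilyloxy)-3,5-bis(3-methylbut-2-enyl)phenyl]-7-(triisopropylsilyloxy)chroman-4-ol (cis) | CC(C)=CCc1cc([C@H]2C[C@@H](O)c3ccc(O[Si](C(C)C)(C(C)C)C(C)C)cc3O2)cc(CC=C(C)C)c1O[Si](C)(C)C(C)(C)C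
F3 | step 3 | 2-[3,5-dibromo-4-(tert-butyldimethylsilyloxy)phenyl]-4,4,5,5-tetramethyl-1,3,2-dioxaborolane | CC(C)(C)[Si](C)(C)Oc1c(Br)cc(B2OC(C)(C)C(C)(C)O2)cc1Br
F4 | step 2 | tert-butyl(2,6-diallylphenoxy)dimethylsilane | C=CCc1cccc(CC=C)c1O[Si](C)(C)C(C)(C)C
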